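## Structural features

Abruquinone B (20) is an isoflavan quinone. Ring A is a benzene ring with methoxy groups at C6, C7 and C8, fused through C4a–C8a to the saturated oxygen heterocycle ring C (O1, C2H2, C3H, C4H2). C3 carries ring B, a 2,3-dimethoxy-1,4-benzoquinone bonded through C1′ (carbonyls at C2′ and C5′, methoxy groups at C3′ and C4′, hydrogen at C6′). C3 is the only stereocentre and is S. It lies between two methylene groups, so it has no stereogenic neighbour and its configuration must come from a reagent or catalyst. The quinone is the fragile group (base, nucleophiles, reductants) and should be formed last. The C3–H bond is also labile whenever C2 is at the aldehyde oxidation level, because it is then α to a carbonyl or oxocarbenium carbon and benzylic to an electron-rich ring. The real difficulty is twofold: setting an isolated benzylic stereocentre, and telling apart two rings that are electronically almost identical. Ring A and the reduced form of ring B are both tetra-oxygenated benzenes with a para O/O pair, so a final oxidative demethylation could not choose between them; the oxygens at C2′ and C5′ must carry a group other than methyl from the start. The key step uses the fact that O1–C8a–C4a–C4 is the heterodiene of an ortho-quinone methide of ring A, while C2–C3 with ring B on C3 is the C=C of an arylacetaldehyde enamine. Joining them forms C3–C4 and O1–C2, closes ring C and sets C3 in one catalytic operation.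

## Logic of the disconnections

**20 to 19 to 18.** No skeletal bond is cut. The C=O groups at C2′ and C5′ are taken back to hydroxyls (19) and these to O–benzyl bonds (18). The reason is that ring A would compete in any oxidative dealkylation, whereas hydrogenolysis removes only benzyl groups and leaves the methyl ethers and the O1–C2 bond alone. The gain is a fully aromatic, robust intermediate. The forward step needs an oxidant that acts only on a free para-hydroquinone; 19 is oxidised in the same flask so that it is never handled in air.

**18 to 17.** The C2–H bond is exchanged for C2–OH. This does not simplify the skeleton, but it raises C2 to the aldehyde oxidation level, which the next cut requires. The forward reduction must capture the C2 cation by hydride faster than C3 can lose its proton.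

**17 to 6 plus 15 (through 16).** The bonds cut are C3–C4 and O1–C2. Cutting here splits the molecule into two arenes of similar size and creates the only stereocentre catalytically. The phenolic carbon of 6 becomes C8a, its three methoxy-bearing carbons become C8, C7 and C6, and its CH2 becomes C4. The CHO carbon of 15 becomes C2 and its CH2 becomes C3. The forward step must favour the cross-reaction over self-condensation of 15 and over oligomerisation of 16, and ring closure must be faster than amine-mediated epimerisation. To help this, 6 (the cheaper partner) is used in slight excess and 15 is used freshly made.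

**6 to 3, 4 and formaldehyde (through 5); 3 to 1 (through 2).** In 6 the aryl–CH2 and CH2–S bonds are cut, which reduces it to a phenol, a one-carbon electrophile and a sulfinate. The forward step needs substitution at the single free ortho position of 3, which the substitution pattern guarantees. The aryl C–O bond of 3 is traced to the aryl–CHO bond of 1, a commodity aldehyde (3 is also sold, but 1 is the cheaper entry). The demand is aryl rather than hydride migration, which the ortho- and para-methoxy groups favour.

**15 to 13 (through 14).** The aldehyde carbon is traced to the internal carbon of a terminal alkene. The arylacetaldehyde is too labile to carry through several steps, and the alkene is a stable stored form of it. The forward cleavage must spare a very electron-rich arene, so osmium/periodate is chosen over ozone.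

**13 to 11 (through 12).** The aryl–CH2 bond (C1′–C3 of the target) is cut to an aryl bromide and an allyl electrophile. The forward step needs a metalation that is faster than attack on the benzylic ether positions.

**11 to 10, 10 to 8 (through 9), 8 to 7.** The C–Br bond, the two O–benzyl bonds and the second ring oxygen are removed in turn, ending at a commercial phenol. Symmetry helps here: 8 and 10 each have two equivalent free ring positions, so bromination has no regiochemical question. The oxidation of 7 must go para to the hydroxyl.

## Other disconnections considered

**Alternative 1:** Ring B is cut at C5′–C6′ and C1′–C2′, back to dimethyl squarate and a vinyl unit on C3. In the forward direction the hydroquinone A1 (the same compound as 19) would come from heating the cyclobutenone adduct A2. A2 would be made by adding the vinyllithium A3 to dimethyl squarate A4. Heating opens the four-membered ring to a dienylketene, which closes by 6π electrocyclisation and tautomerises.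
- In its favour: the oxygen pattern of ring B is delivered without any regiochemical choice. Ring B needs no protecting groups and arrives one mild oxidation from 20. The two rings are differentiated automatically. On these three points it is equal to or better than the chosen plan, and its endgame is shorter.
- Against it: the sequence does not create C3. A3 would have to be made enantiopure beforehand, by a separate asymmetric step and several functional-group changes, with C3 α to a carbonyl-type group on the way and therefore at risk. A3 must also add only once to A4 at low temperature.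
- Comparison: mechanistically the pericyclic cascade is more predictable than the kinetically balanced organocatalytic step. Structurally it leaves the main problem, the stereocentre, unsolved, and the total count would probably be several steps longer than the chosen route.

**Alternative 2:** The cut is C3–C1′, with a temporary C4–O bond. The chromene A5 would react with a 2,3-dimethoxy-1,4-benzoquinone under a chiral Lewis acid of tetravalent titanium (TiCl4/Ti(OiPr)4 with a TADDOL diol) to give the cis-fused pterocarpan A6. The quinone partner A7 is the same compound as 8. Hydrogenolysis of the benzylic C–O bond of A6 would give A1, and oxidation would give 20.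
- In its favour: it is the shortest plan. A5 should be two steps from 3, and the whole route about seven steps against ten; on step economy it is clearly better. It needs no protecting groups. The symmetry of A7 removes any regiochemical question. No intermediate has a carbonyl next to C3, so on configurational stability after the key step it is also better.
- Against it: the chirality source is a stoichiometric, moisture-sensitive titanium complex whose level and sense of induction are hard to predict for a new substrate pair. (2+2) adducts and acid-induced oligomerisation of the electron-rich A5 are expected competitors. A7, with two donor groups, is a weak electrophile.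
- Comparison: both plans form two bonds and one ring in the key step. The chosen plan is preferred only because its stereocontrol is catalytic and rests on a well-understood facial model; it is not shorter.

**Alternative 3:** The cuts are C4a–C8a and O1–C2; ring A is built from a squarate. Heating the cyclobutenone A8 would give a dienylketene that closes to the ring A phenol. Cs2CO3 would then let the phenoxide displace the mesylate (6-exo-tet) to give the chroman A9, the same compound as 18.
- In its favour: 18 is reached directly at the ether oxidation level, so there is no lactol and no cation next to C3. The stereocentre could be set earlier by a robust auxiliary alkylation at a position that cannot epimerise. On these points it is equal to or better than the chosen plan. The endgame from A9 is identical.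
- Against it: ring A is built from scratch although it is available fully substituted from 1. A8 needs a side chain that carries the stereocentre and a masked alcohol, brought in as an alkenyl-metal reagent, because a mesylate would not survive that reagent. It also needs O-methylation of a tertiary alkoxide of the A4 adduct.
- Comparison: the mechanism is sound and regiospecific, but convergence and step economy are clearly poorer than in the chosen plan.

Key step: step 8

Remark on the chemistry: the anomeric centre C2 of 17 is not controlled and is carried as a mixture, because step 9 removes it; C3 is the only centre that has to be set.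

## Route

Step 1
Reactants: 1 2,3,4-trimethoxybenzaldehyde
Product: 3 2,3,4-trimethoxyphenol, via aryl formate 2 (not isolated)
Conditions: 30% H2O2, H2SO4 (cat.), MeOH, rt
Reagents that add atoms: hydrogen peroxide, OO
Why: Acid-catalysed Dakin oxidation: the peroxide adduct of the aldehyde rearranges with aryl migration (Baeyer–Villiger type), which the ortho- and para-methoxy groups favour over hydride migration, and formate 2 is methanolysed in the same pot.

Step 2
Reactants: 3 2,3,4-trimethoxyphenol; 4 sodium p-toluenesulfinate
Product: 6 2,3,4-trimethoxy-6-(tosylmethyl)phenol, via hydroxymethylphenol 5 (not isolated)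
Conditions: 37% aq. CH2O, HCO2H/H2O, rt
Reagents that add atoms: formaldehyde, C=O
Why: Mannich-type three-component sulfonylmethylation of an electron-rich phenol: 3 is hydroxymethylated at C6, its only free position ortho to the hydroxyl, acid ionises 5 to the benzylic cation, and the sulfinate captures it at sulfur to give a sulfone that should crystallise.

Step 3
Reactants: 7 2,3-dimethoxyphenol
Product: 8 2,3-dimethoxy-1,4-benzoquinone
Conditions: (KSO3)2NO, KH2PO4, H2O/acetone, 0 °C → rt
Reagents that add atoms: potassium nitrosodisulfonate, [K+].[K+].[O]N(S(=O)(=O)[O-])S(=O)(=O)[O-]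
Why: Teuber oxidation: the nitroxyl radical removes the phenolic hydrogen and a second equivalent couples through oxygen at the free, activated para carbon, which then loses imidodisulfonate, so the 1,4-quinone should prevail over the ortho-quinone.

Step 4
Reactants: 8 2,3-dimethoxy-1,4-benzoquinone
Product: 10 1,4-bis(benzyloxy)-2,3-dimethoxybenzene, via hydroquinone 9 (not isolated)
Conditions: Na2S2O4, Bu4NBr, THF/H2O, rt; then aq. KOH, BnBr, rt, N2
Reagents that add atoms: benzyl bromide, BrCc1ccccc1
Why: Reductive alkylation of a quinone: dithionite gives hydroquinone 9, which is doubly O-benzylated under phase-transfer Williamson conditions without exposure to air; the benzyl groups mark the two oxygens that must become carbonyls again.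

Step 5
Reactants: 10 1,4-bis(benzyloxy)-2,3-dimethoxybenzene
Product: 11 1,4-bis(benzyloxy)-5-bromo-2,3-dimethoxybenzene
Conditions: NBS (1.0 equiv), MeCN, 0 °C → rt
Reagents that add atoms: N-bromosuccinimide, O=C1CCC(=O)N1Br
Why: Electrophilic aromatic bromination: the two free positions of 10 are equivalent by symmetry and strongly activated, one equivalent of NBS in a polar solvent should stop at the monobromide because bromine deactivates the ring, and the benzyl phenyl rings are far less reactive.

Step 6
Reactants: 11 1,4-bis(benzyloxy)-5-bromo-2,3-dimethoxybenzene
Product: 13 1,4-bis(benzyloxy)-2,3-dimethoxy-5-(prop-2-en-1-yl)benzene, via aryllithium 12 (not isolated)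
Conditions: n-BuLi, THF, −78 °C; then CuBr·SMe2 (10 mol %), allyl bromide, −78 → 0 °C
Reagents that add atoms: allyl bromide, C=CCBr
Why: Bromine–lithium exchange at −78 °C is faster than deprotonation of the benzylic ether positions, and aryllithium 12 is allylated by allyl bromide under monovalent copper catalysis (SN2 and SN2′ give the same product).

Step 7
Reactants: 13 1,4-bis(benzyloxy)-2,3-dimethoxy-5-(prop-2-en-1-yl)benzene
Product: 15 [2,5-bis(benzyloxy)-3,4-dimethoxyphenyl]acetaldehyde, via diol 14 (not isolated)
Conditions: K2OsO4·2H2O (2 mol %), NaIO4, 2,6-lutidine, dioxane/H2O, rt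
Reagents that add atoms: sodium periodate (terminal oxidant; its oxygen reaches the product through the osmium catalyst), [Na+].[O-]I(=O)(=O)=O
Why: Lemieux–Johnson cleavage: osmylation is selective for the monosubstituted alkene, periodate cleaves diol 14 and re-oxidises osmium, and 2,6-lutidine suppresses α-hydroxylation. This avoids ozone, which could attack the tetra-oxygenated arene, and 15 is used at once without chromatography.

Step 8
Reactants: 6 2,3,4-trimethoxy-6-(tosylmethyl)phenol (1.3 equiv); 15 [2,5-bis(benzyloxy)-3,4-dimethoxyphenyl]acetaldehyde
Product: 17 (3S)-3-[2,5-bis(benzyloxy)-3,4-dimethoxyphenyl]-6,7,8-trimethoxychroman-2-ol (both anomers), via quinone methide 16 (not isolated)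
Conditions: (S)-2-[diphenyl(trimethylsilyloxy)methyl]pyrrolidine (20 mol %), Na2CO3, CH2Cl2/H2O (10:1), 0 °C → rt
Reagents that add atoms: water, O
Why: Carbonate deprotonates the phenol of 6 and the phenoxide expels p-toluenesulfinate to give quinone methide 16, which stays at low concentration because the sulfinate can add back. Aldehyde 15 condenses with the (S)-prolinol silyl ether to the E-enamine, whose C3 attacks the exocyclic CH2 of 16 (C3–C4 bond) and restores the aromaticity of ring A; the phenoxide then adds to the iminium carbon (O1–C2) and water hydrolyses the N,O-acetal to lactol 17 and free catalyst. The closest known reaction type is the secondary-amine-catalysed inverse-demand oxa-Diels–Alder, (4+2), reaction of aldehydes with ortho-quinone methides released from 2-(sulfonylmethyl)phenols. Ring C closes in a 6-exo-trig mode, either stepwise (Michael addition, then hemiaminal formation) or as a strongly asynchronous cycloaddition. C3 is controlled by the catalyst: the diphenyl(silyloxy)methyl group shields the Re face of the enamine, so 16 approaches the Si face, which corresponds to 3S by the same facial model that holds for α-functionalisation of aldehydes with this catalyst. The step needs chemoselectivity for the cross-reaction over self-aldol condensation of 15 and self-addition of 16; the base-gated release of 16 and the high electrophilicity of its unsubstituted methide terminus should secure it. It also needs retention of the C3 configuration, which ring closure to the aminal and lactol protects by removing the α-aryl aldehyde from the enamine equilibrium. The reaction is stopped as soon as 15 is consumed and 17 is taken on without delay.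

Step 9
Reactants: 17 (3S)-3-[2,5-bis(benzyloxy)-3,4-dimethoxyphenyl]-6,7,8-trimethoxychroman-2-ol
Product: 18 (3S)-3-[2,5-bis(benzyloxy)-3,4-dimethoxyphenyl]-6,7,8-trimethoxychroman
Conditions: Et3SiH (excess), BF3·OEt2, CH2Cl2, −78 → −40 °C
Reagents that add atoms: none
Why: Ionic hydrogenation of a lactol: BF3 ionises the anomeric C2–OH to the cyclic aryloxocarbenium ion and Et3SiH, present in excess before the Lewis acid is added, delivers hydride to C2. At low temperature hydride capture should be faster than loss of H3, so C3 stays S; no bond to C3 changes and the descriptor is unchanged.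

Step 10
Reactants: 18 (3S)-3-[2,5-bis(benzyloxy)-3,4-dimethoxyphenyl]-6,7,8-trimethoxychroman
Product: 20 abruquinone B [2,3-dimethoxy-5-[(3S)-6,7,8-trimethoxychroman-3-yl]cyclohexa-2,5-diene-1,4-dione], via hydroquinone 19 (not isolated)
Conditions: H2 (1 atm), Pd/C, EtOAc, rt; filter; then Ag2O, MgSO4, rt
Reagents that add atoms: none
Why: Hydrogenolysis cleaves only the two O–benzyl bonds (O1–C2 is not benzylic and C4 bears no heteroatom), and Ag2O then oxidises the para-hydroquinone 19 to the quinone. Ring A cannot be oxidised without losing an alkyl group, and C3 is not touched.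

## Compound list

1 | 2,3,4-trimethoxybenzaldehyde | COc1ccc(C=O)c(OC)c1OC | starting material
2 | 2,3,4-trimethoxyphenyl formate | COc1ccc(OC=O)c(OC)c1OC | intermediate
3 | 2,3,4-trimethoxyphenol | COc1ccc(O)c(OC)c1OC | intermediate
4 | sodium p-toluenesulfinate | Cc1ccc(cc1)S(=O)[O-].[Na+] | starting material
5 | 6-(hydroxymethyl)-2,3,4-trimethoxyphenol | COc1cc(CO)c(O)c(OC)c1OC | intermediate
6 | 2,3,4-trimethoxy-6-(tosylmethyl)phenol | COc1cc(CS(=O)(=O)c2ccc(C)cc2)c(O)c(OC)c1OC | intermediate
7 | 2,3-dimethoxyphenol | COc1cccc(O)c1OC | starting material
8 | 2,3-dimethoxy-1,4-benzoquinone | COC1=C(OC)C(=O)C=CC1=O | intermediate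
9 | 2,3-dimethoxybenzene-1,4-diol | COc1c(O)ccc(O)c1OC | intermediate
10 | 1,4-bis(benzyloxy)-2,3-dimethoxybenzene | COc1c(OCc2ccccc2)ccc(OCc2ccccc2)c1OC | intermediate
11 | 1,4-bis(benzyloxy)-5-bromo-2,3-dimethoxybenzene | Brc1cc(OCc2ccccc2)c(OC)c(OC)c1OCc1ccccc1 | intermediate
12 | [2,5-bis(benzyloxy)-3,4-dimethoxyphenyl]lithium | [Li]c1cc(OCc2ccccc2)c(OC)c(OC)c1OCc1ccccc1 | intermediate
13 | 1,4-bis(benzyloxy)-2,3-dimethoxy-5-(prop-2-en-1-yl)benzene | C=CCc1cc(OCc2ccccc2)c(OC)c(OC)c1OCc1ccccc1 | intermediate
14 | 3-[2,5-bis(benzyloxy)-3,4-dimethoxyphenyl]propane-1,2-diol (racemic) | OCC(O)Cc1cc(OCc2ccccc2)c(OC)c(OC)c1OCc1ccccc1 | intermediate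
15 | [2,5-bis(benzyloxy)-3,4-dimethoxyphenyl]acetaldehyde | O=CCc1cc(OCc2ccccc2)c(OC)c(OC)c1OCc1ccccc1 | intermediate
16 | 2,3,4-trimethoxy-6-methylidenecyclohexa-2,4-dien-1-one | O=C1C(=C)C=C(OC)C(OC)=C1OC | intermediate
17 | (3S)-3-[2,5-bis(benzyloxy)-3,4-dimethoxyphenyl]-6,7,8-trimethoxychroman-2-ol (both anomers) | OC1Oc2c(OC)c(OC)c(OC)cc2C[C@H]1c1cc(OCc2ccccc2)c(OC)c(OC)c1OCc1ccccc1 | intermediate
18 | (3S)-3-[2,5-bis(benzyloxy)-3,4-dimethoxyphenyl]-6,7,8-trimethoxychroman | COc1c(OC)c(OCc2ccccc2)cc([C@H]2COc3c(cc(OC)c(OC)c3OC)C2)c1OCc1ccccc1 | intermediate
19 | (3S)-3-(2,5-dihydroxy-3,4-dimethoxyphenyl)-6,7,8-trimethoxychroman | COc1c(OC)c(O)c([C@H]2COc3c(cc(OC)c(OC)c3OC)C2)cc1O | intermediate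
20 | abruquinone B, 2,3-dimethoxy-5-[(3S)-6,7,8-trimethoxychroman-3-yl]cyclohexa-2,5-diene-1,4-dione | COC1=C(OC)C(=O)C([C@H]2COc3c(cc(OC)c(OC)c3OC)C2)=CC1=O | target

## Step count and least certain steps

Total: 10 steps. Longest linear sequence: 8 steps (steps 3 to 10, from 7). The ring A arm is 5 steps (steps 1, 2, 8, 9, 10).

The uncertain steps are listed from the end of the route backwards.

**Step 9 (lactol reduction).** The likely failure is erosion of the C3 configuration. The oxocarbenium ion can lose the C3 proton to give an enol ether that is reprotonated without facial control; the cation could also be captured by an electron-rich ring in a Friedel–Crafts sense. The fallback sets out from 17 and comes back at 18 and never forms a cation at C2. NaBH4 (THF/MeOH, 0 °C) should reduce the open hydroxy-aldehyde form of 17 to the diol 6-{(2S)-2-[2,5-bis(benzyloxy)-3,4-dimethoxyphenyl]-3-hydroxypropyl}-2,3,4-trimethoxyphenol F1. A Mitsunobu reaction (PPh3, DIAD, THF) should then close ring C by O-alkylation of the phenol with the primary alcohol, giving 18.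

**Step 8 (key step).** Three processes could spoil it: amine-mediated epimerisation of the α-aryl centre through the open form of the product, self-aldol condensation of 15 under base and amine, and oligomerisation of the unsubstituted quinone methide when its release is not matched to the enamine concentration. The fallback replaces catalysis by an oxazolidinone-auxiliary (Evans) alkylation; it sets out from 15 and from 3 and comes back at 18.
- Pinnick oxidation of 15 (NaClO2, NaH2PO4, 2-methylbut-2-ene, t-BuOH/H2O) should give [2,5-bis(benzyloxy)-3,4-dimethoxyphenyl]acetic acid F2.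
- Its pivaloyl mixed anhydride (PivCl, Et3N) should acylate lithiated (S)-4-benzyl-1,3-oxazolidin-2-one to give (4S)-4-benzyl-3-{[2,5-bis(benzyloxy)-3,4-dimethoxyphenyl]acetyl}-1,3-oxazolidin-2-one F3.
- In parallel 3 is protected (MOMCl, i-Pr2NEt) as 1,2,3-trimethoxy-4-(methoxymethoxy)benzene F4. Lithiation ortho to the acetal oxygen (n-BuLi, TMEDA, THF, 0 °C) and a paraformaldehyde quench should give [3,4,5-trimethoxy-2-(methoxymethoxy)phenyl]methanol F5. CBr4/PPh3 should convert it into 1-(bromomethyl)-3,4,5-trimethoxy-2-(methoxymethoxy)benzene F6.
- The sodium Z-enolate of F3 (NaN(SiMe3)2, THF, −78 °C) should be alkylated by F6 on the face away from the benzyl group of the auxiliary. This should give (4S)-4-benzyl-3-{(2S)-2-[2,5-bis(benzyloxy)-3,4-dimethoxyphenyl]-3-[3,4,5-trimethoxy-2-(methoxymethoxy)phenyl]propanoyl}-1,3-oxazolidin-2-one F7.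
- LiBH4 (THF, a little water) should remove the auxiliary and give (2S)-2-[2,5-bis(benzyloxy)-3,4-dimethoxyphenyl]-3-[3,4,5-trimethoxy-2-(methoxymethoxy)phenyl]propan-1-ol F8.
- HCl in MeOH should free the phenol to give the diol 6-{(2S)-2-[2,5-bis(benzyloxy)-3,4-dimethoxyphenyl]-3-hydroxypropyl}-2,3,4-trimethoxyphenol F1 of the preceding fallback, and the same Mitsunobu closure should give 18.

**Step 7 (oxidative cleavage).** The likely failures are over-oxidation (α-hydroxylation, or further cleavage towards the benzaldehyde) and self-condensation of the arylacetaldehyde during work-up. The fallback sets out from 11 and comes back at 15; it uses no oxidant and also bypasses step 6. Suzuki–Miyaura coupling of 11 with (E)-2-(2-ethoxyethenyl)-4,4,5,5-tetramethyl-1,3,2-dioxaborolane (Pd(OAc)2, SPhos, K3PO4, dioxane/H2O, 80 °C) should give the enol ether 1,4-bis(benzyloxy)-5-[(E)-2-ethoxyethenyl]-2,3-dimethoxybenzene F9. Brief hydrolysis (aq. HCl, THF, rt) should release 15 just before use.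

**Step 6 (lithiation and allylation).** The likely failures are deprotonation of a benzylic ether position by the aryllithium, followed by anionic rearrangement, or simple protonation to the debrominated arene. The fallback sets out from 11 and comes back at 13 without an organolithium: Suzuki–Miyaura coupling with allylboronic acid pinacol ester (Pd(dppf)Cl2, CsF, THF, reflux). It passes through no new compound.

**Step 2 (sulfonylmethylation).** The likely failure is C-alkylation of a second molecule of 3 by the benzylic cation (diarylmethane formation), or partial attack at C5. The fallback sets out from 3 and comes back at 6, introducing the carbon at the aldehyde level, where over-alkylation is impossible. Ortho-formylation (MgCl2, Et3N, paraformaldehyde, MeCN, reflux) should give 2-hydroxy-3,4,5-trimethoxybenzaldehyde F10. NaBH4 should reduce it to 5, which is isolated this time. Treating 5 with 4 in formic acid should give 6.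

## Further compounds

F1 | step 9 | 6-{(2S)-2-[2,5-bis(benzyloxy)-3,4-dimethoxyphenyl]-3-hydroxypropyl}-2,3,4-trimethoxyphenol | OC[C@@H](Cc1cc(OC)c(OC)c(OC)c1O)c1cc(OCc2ccccc2)c(OC)c(OC)c1OCc1ccccc1
F2 | step 8 | [2,5-bis(benzyloxy)-3,4-dimethoxyphenyl]acetic acid | OC(=O)Cc1cc(OCc2ccccc2)c(OC)c(OC)c1OCc1ccccc1
F3 | step 8 | (4S)-4-benzyl-3-{[2,5-bis(benzyloxy)-3,4-dimethoxyphenyl]acetyl}-1,3-oxazolidin-2-one | O=C(Cc1cc(OCc2ccccc2)c(OC)c(OC)c1OCc1ccccc1)N1[C@@H](Cc2ccccc2)COC1=O
F4 | step 8 | 1,2,3-trimethoxy-4-(methoxymethoxy)benzene | COCOc1ccc(OC)c(OC)c1OC
F5 | step 8 | [3,4,5-trimethoxy-2-(methoxymethoxy)phenyl]methanol | COCOc1c(CO)cc(OC)c(OC)c1OC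
F6 | step 8 | 1-(bromomethyl)-3,4,5-trimethoxy-2-(methoxymethoxy)benzene | COCOc1c(CBr)cc(OC)c(OC)c1OC
F7 | step 8 | (4S)-4-benzyl-3-{(2S)-2-[2,5-bis(benzyloxy)-3,4-dimethoxyphenyl]-3-[3,4,5-trimethoxy-2-(methoxymethoxy)phenyl]propanoyl}-1,3-oxazolidin-2-one | O=C([C@@H](Cc1cc(OC)c(OC)c(OC)c1OCOC)c1cc(OCc2ccccc2)c(OC)c(OC)c1OCc1ccccc1)N1[C@@H](Cc2ccccc2)COC1=O
F8 | step 8 | (2S)-2-[2,5-bis(benzyloxy)-3,4-dimethoxyphenyl]-3-[3,4,5-trimethoxy-2-(methoxymethoxy)phenyl]propan-1-ol | OC[C@@H](Cc1cc(OC)c(OC)c(OC)c1OCOC)c1cc(OCc2ccccc2)c(OC)c(OC)c1OCc1ccccc1
F9 | step 7 | 1,4-bis(benzyloxy)-5-[(E)-2-ethoxyethenyl]-2,3-dimethoxybenzene | CCO/C=C/c1cc(OCc2ccccc2)c(OC)c(OC)c1OCc1ccccc1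
F0 | step 6 | none | none
F10 | step 2 | 2-hydroxy-3,4,5-trimethoxybenzaldehyde | COc1cc(C=O)c(O)c(OC)c1OC
A1 | alternative 1 | (3S)-3-(2,5-dihydroxy-3,4-dimethoxyphenyl)-6,7,8-trimethoxychroman (identical with 19) | COc1c(OC)c(O)c([C@H]2COc3c(cc(OC)c(OC)c3OC)C2)cc1O
A2 | alternative 1 | 4-hydroxy-2,3-dimethoxy-4-{1-[(3S)-6,7,8-trimethoxychroman-3-yl]ethenyl}cyclobut-2-en-1-one (carbinol centre uncontrolled) | COC1=C(OC)C(O)(C(=C)[C@H]2COc3c(cc(OC)c(OC)c3OC)C2)C1=O
A3 | alternative 1 | {1-[(3S)-6,7,8-trimethoxychroman-3-yl]ethenyl}lithium | [Li]C(=C)[C@H]1COc2c(cc(OC)c(OC)c2OC)C1
A4 | alternative 1 | dimethyl squarate (3,4-dimethoxycyclobut-3-ene-1,2-dione) | COC1=C(OC)C(=O)C1=O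
A5 | alternative 2 | 6,7,8-trimethoxy-2H-chromene | COc1cc2C=CCOc2c(OC)c1OC
A6 | alternative 2 | (6aS,11aS)-8-hydroxy-2,3,4,9,10-pentamethoxypterocarpan | COc1cc2[C@H]3Oc4c(OC)c(OC)c(O)cc4[C@H]3COc2c(OC)c1OC
A7 | alternative 2 | 2,3-dimethoxy-1,4-benzoquinone (identical with 8) | COC1=C(OC)C(=O)C=CC1=O
A8 | alternative 3 | (2S,4E)-2-[2,5-bis(benzyloxy)-3,4-dimethoxyphenyl]-5-(1,2,3-trimethoxy-4-oxocyclobut-2-en-1-yl)pent-4-en-1-yl methanesulfonate (ring centre uncontrolled) | COC1=C(OC)C(OC)(/C=C/C[C@H](COS(C)(=O)=O)c2cc(OCc3ccccc3)c(OC)c(OC)c2OCc2ccccc2)C1=O
A9 | alternative 3 | (3S)-3-[2,5-bis(benzyloxy)-3,4-dimethoxyphenyl]-6,7,8-trimethoxychroman (identical with 18) | COc1c(OC)c(OCc2ccccc2)cc([C@H]2COc3c(cc(OC)c(OC)c3OC)C2)c1OCc1ccccc1
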